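**Plan**

1. Labdane numbering is used throughout: ring A is C1–C5 and C10, ring B is C5–C10, C18 and C19 are the equatorial and axial carbons on C4, C17 is the methyl on C8 and C20 the methyl on C10.
2. Retrosynthetic cuts, in order: the ester C–O bonds at C15 (malonate) and C18 (angelate); C8–C17 (methyl via the 8(17)-alkene and its epoxide) and the C19–O bond; C11–C12 (Wittig); C5–C10 together with C8–C9 (intramolecular Diels–Alder); C7–C8 (cross-metathesis) and C3–C4 (malonate alkylation).
3. Enabling feature: ring B holds the trans ring-fusion bond C5–C10 flanked by C9 and the carbinol carbon C8, so it is a cyclohexene retron whose four-carbon tether C1–C4 is ring A; C4 with two identical oxymethyl arms keeps the triene achiral.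
4. Forward: the C11–C3 chain from geranyl acetate is joined to C4 of allylmalonate, the allyl group is grown into the C5–C8 silyloxydiene, one catalytic cycloaddition closes ring B and ring A together, then the C12–C15 chain is attached at C11 and C4, C8, C18 and C15 are finished.
5. Stereochemistry: C5, C9 and C10 come from the catalyst-controlled endo cycloaddition of the (E,E)-diene and the (E)-enal; C13 from (R)-2-methylsuccinic acid 4-tert-butyl ester; C4 from acylating the equatorial arm of the rigid trans-decalin; C8 from epoxidation anti to C20 followed by hydride opening.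

Key step: step 11

Assumption: the (S)-configured oxazaborolidinium ion is taken to expose the C9 Re/C10 Si face of the bound enal; if the first adduct proves antipodal, the catalyst made in the same way from (R)-diphenylprolinol takes its place.

**Route**

Step 1
Reactants: 1 geranyl acetate
Product: 4 (2E)-6-hydroxy-3-methylhex-2-en-1-yl acetate, via ozonide 2 (not isolated), via aldehyde 3 (not isolated)
Conditions: O3 (about 1 equiv), CH2Cl2, −78 °C; then NaBH4, MeOH, −78 → 0 °C
Reagents that add atoms: ozone, [O-][O+]=O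
Why: Ozonolysis with reductive work-up; the electron-rich 6,7-alkene should react much faster than the 2,3-alkene, which is deactivated by the allylic acetate, and NaBH4 reduces the ozonide to the primary alcohol without cleaving the acetate at low temperature.

Step 2
Reactants: 4 (2E)-6-hydroxy-3-methylhex-2-en-1-yl acetate
Product: 5 (2E)-6-iodo-3-methylhex-2-en-1-yl acetate
Conditions: I2, PPh3, imidazole, CH2Cl2, 0 °C → rt
Reagents that add atoms: iodine, II
Why: Appel-type iodination of an unhindered primary alcohol by SN2 displacement of the oxyphosphonium group; the allylic acetate is inert.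

Step 3
Reactants: 6 diethyl allylmalonate; 5 (2E)-6-iodo-3-methylhex-2-en-1-yl acetate
Product: 8 diethyl 2-[(4E)-6-acetoxy-4-methylhex-4-en-1-yl]-2-allylmalonate, via sodium enolate 7 (not isolated)
Conditions: NaH, THF–DMF, 0 °C; then 5, rt → 50 °C
Reagents that add atoms: none
Why: Malonic ester alkylation; the soft enolate displaces the primary iodide by SN2 and forms the C3–C4 bond, creating the quaternary but still achiral C4.

Step 4
Reactants: 8 diethyl 2-[(4E)-6-acetoxy-4-methylhex-4-en-1-yl]-2-allylmalonate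
Product: 9 2-allyl-2-[(4E)-6-hydroxy-4-methylhex-4-en-1-yl]propane-1,3-diol
Conditions: LiAlH4, THF, 0 °C → rt
Reagents that add atoms: none
Why: Hydride reduction of both ethyl esters gives the two identical hydroxymethyl arms on C4; the acetate, no longer needed, is cleaved in the same operation.

Step 5
Reactants: 9 2-allyl-2-[(4E)-6-hydroxy-4-methylhex-4-en-1-yl]propane-1,3-diol
Product: 10 (2E)-6-(5-allyl-2,2-dimethyl-1,3-dioxan-5-yl)-3-methylhex-2-en-1-ol
Conditions: 2,2-dimethoxypropane, PPTS (cat.), acetone, rt; aq. NaHCO3 work-up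
Reagents that add atoms: 2,2-dimethoxypropane, COC(C)(C)OC
Why: Acid-catalysed ketalisation; the 2,2-disubstituted propane-1,3-diol closes the six-membered acetonide readily, and any mixed ketal on the allylic hydroxy group is lost on aqueous work-up.

Step 6
Reactants: 10 (2E)-6-(5-allyl-2,2-dimethyl-1,3-dioxan-5-yl)-3-methylhex-2-en-1-ol
Product: 11 (2E)-6-(5-allyl-2,2-dimethyl-1,3-dioxan-5-yl)-3-methylhex-2-en-1-yl pivalate
Conditions: t-BuCOCl, pyridine, DMAP (cat.), CH2Cl2, 0 °C
Reagents that add atoms: pivaloyl chloride, CC(C)(C)C(=O)Cl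
Why: Acylation of the primary allylic alcohol; the pivalate masks C11 during dienol ether formation, has no enolisable hydrogen and can later be removed by hydride without acid or fluoride.

Step 7
Reactants: 11 (2E)-6-(5-allyl-2,2-dimethyl-1,3-dioxan-5-yl)-3-methylhex-2-en-1-yl pivalate; 12 acrolein
Product: 13 (2E)-6-{2,2-dimethyl-5-[(2E)-4-oxobut-2-en-1-yl]-1,3-dioxan-5-yl}-3-methylhex-2-en-1-yl pivalate
Conditions: acrolein (excess), second-generation Hoveyda–Grubbs catalyst RuCl2(SIMes)(=CH-C6H4-2-OiPr) (5 mol %), CH2Cl2, 40 °C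
Reagents that add atoms: none
Why: Olefin cross-metathesis of the terminal alkene with an electron-poor partner forms the C7–C8 bond as the (E)-enal; the trisubstituted alkene should not take part.

Step 8
Reactants: 13 (2E)-6-{2,2-dimethyl-5-[(2E)-4-oxobut-2-en-1-yl]-1,3-dioxan-5-yl}-3-methylhex-2-en-1-yl pivalate
Product: 14 (2E)-6-{5-[(1E,3E)-4-(tert-butyldimethylsilyloxy)buta-1,3-dien-1-yl]-2,2-dimethyl-1,3-dioxan-5-yl}-3-methylhex-2-en-1-yl pivalate
Conditions: TBSOTf, Et3N, Et2O, 0 °C → rt
Reagents that add atoms: tert-butyldimethylsilyl trifluoromethanesulfonate, CC(C)(C)[Si](C)(C)OS(=O)(=O)C(F)(F)F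
Why: Vinylogous silyl enol ether formation (O-silylation, then γ-deprotonation at C5 by the amine) gives the 1-silyloxydiene, the (E,E)-isomer being expected to predominate because C4 is quaternary and bulky.

Step 9
Reactants: 14 (2E)-6-{5-[(1E,3E)-4-(tert-butyldimethylsilyloxy)buta-1,3-dien-1-yl]-2,2-dimethyl-1,3-dioxan-5-yl}-3-methylhex-2-en-1-yl pivalate
Product: 15 (2E)-6-{5-[(1E,3E)-4-(tert-butyldimethylsilyloxy)buta-1,3-dien-1-yl]-2,2-dimethyl-1,3-dioxan-5-yl}-3-methylhex-2-en-1-ol
Conditions: i-Bu2AlH, CH2Cl2, −78 °C; aq. Rochelle salt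
Reagents that add atoms: none
Why: Reductive ester cleavage under aprotic conditions frees the allylic alcohol while the acid- and fluoride-sensitive silyl dienol ether and the acetonide should remain intact.

Step 10
Reactants: 15 (2E)-6-{5-[(1E,3E)-4-(tert-butyldimethylsilyloxy)buta-1,3-dien-1-yl]-2,2-dimethyl-1,3-dioxan-5-yl}-3-methylhex-2-en-1-ol
Product: 16 (2E)-6-{5-[(1E,3E)-4-(tert-butyldimethylsilyloxy)buta-1,3-dien-1-yl]-2,2-dimethyl-1,3-dioxan-5-yl}-3-methylhex-2-enal (achiral triene)
Conditions: MnO2, CH2Cl2, rt; used at once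
Reagents that add atoms: none
Why: Chemoselective allylic oxidation with MnO2 under neutral conditions gives the (E)-enal without E/Z isomerisation and should not touch the dienol ether.

Step 11
Reactants: 16 (2E)-6-{5-[(1E,3E)-4-(tert-butyldimethylsilyloxy)buta-1,3-dien-1-yl]-2,2-dimethyl-1,3-dioxan-5-yl}-3-methylhex-2-enal
Product: 17 (4a'R,5'S,6'R,8a'S)-6'-(tert-butyldimethylsilyloxy)-2,2,4a'-trimethyl-3',4',4a',5',6',8a'-hexahydro-2'H-spiro[1,3-dioxane-5,1'-naphthalene]-5'-carbaldehyde (labdane locants 5S,8R,9S,10R; trans-fused, with CHO, 10-CH3 and 8-OTBS on one face and H-5 on the other)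
Conditions: (S)-oxazaborolidinium triflimide (20 mol %; (S)-3,3-diphenyl-1-(o-tolyl)tetrahydro-1H,3H-pyrrolo[1,2-c][1,3,2]oxazaborole protonated with HNTf2), CH2Cl2, −78 → −20 °C; Et3N quench
Reagents that add atoms: none
Why: Proposed new method: the formyl oxygen binds to boron of the chiral oxazaborolidinium ion, which lowers the LUMO of the s-trans enal, while the silyloxy group raises the diene HOMO and puts its largest coefficient on C5, so a concerted but asynchronous [4+2] cycloaddition with the C5–C10 bond leading is expected; the closest known reaction type is the oxazaborolidinium- or iminium-catalysed intramolecular Diels–Alder reaction of 1,7,9-decatrienals to trans-decalins, which has not been shown for a β,β-disubstituted enal that creates an angular quaternary carbon. Ring B (C5–C10) closes as the cyclohexene of the cycloaddition through the new bonds C5–C10 and C8–C9, and ring A (C1–C5, C10) closes at the same moment as the six-membered tether ring through the C5–C10 bond. The (E)-enal geometry is transferred suprafacially and places the formyl group on C9 cis to the methyl group on C10, and the (E,E)-diene geometry places C4 on C5 and the silyloxy group on C8 cis to each other. The endo position of the formyl group with the tether anti relates these two pairs and gives the trans ring fusion (H-5 trans to the C10 methyl, C8–O cis to C11), and the catalyst, which shields one face of the bound enal, decides the absolute sense (C5 adds to the Si face of C10). The step needs endo over exo addition, one enal face over the other and cycloaddition over desilylative Mukaiyama–Michael paths; the first is secured by the Lewis-acid-bound formyl group and the chair-like four-carbon tether carrying the gem-disubstituted C4, the second by the catalyst, and the third by the bulky tert-butyldimethylsilyl group and the low temperature.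

Step 12
Reactants: 18 (2R)-4-tert-butoxy-2-methyl-4-oxobutanoic acid
Product: 19 tert-butyl (3R)-4-hydroxy-3-methylbutanoate
Conditions: BH3·SMe2, THF, 0 °C → rt; MeOH quench
Reagents that add atoms: none
Why: Chemoselective borane reduction of the carboxylic acid (via an acyloxyborane) in the presence of the tert-butyl ester; the stereocentre is not touched.

Step 13
Reactants: 19 tert-butyl (3R)-4-hydroxy-3-methylbutanoate
Product: 20 tert-butyl (3R)-4-iodo-3-methylbutanoate
Conditions: I2, PPh3, imidazole, CH2Cl2, 0 °C → rt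
Reagents that add atoms: iodine, II
Why: Appel-type iodination of the primary alcohol; the tert-butyl ester resists lactonisation and the adjacent stereocentre is not involved.

Step 14
Reactants: 20 tert-butyl (3R)-4-iodo-3-methylbutanoate
Product: 21 [(2R)-4-tert-butoxy-2-methyl-4-oxobutyl]triphenylphosphonium iodide
Conditions: PPh3, MeCN, reflux
Reagents that add atoms: triphenylphosphine, c1ccc(cc1)P(c1ccccc1)c1ccccc1
Why: SN2 quaternisation of triphenylphosphine by the β-branched primary iodide gives the Wittig salt.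

Step 15
Reactants: 17 cycloadduct aldehyde (see step 11); 21 [(2R)-4-tert-butoxy-2-methyl-4-oxobutyl]triphenylphosphonium iodide
Product: 23 tert-butyl (3R,4Z)-5-[(4a'R,5'S,6'R,8a'S)-6'-(tert-butyldimethylsilyloxy)-2,2,4a'-trimethyl-3',4',4a',5',6',8a'-hexahydro-2'H-spiro[1,3-dioxane-5,1'-naphthalen]-5'-yl]-3-methylpent-4-enoate, via phosphorus ylide 22 (not isolated)
Conditions: 21, NaN(SiMe3)2, THF, −78 → 0 °C; then 17, −78 °C → rt
Reagents that add atoms: none
Why: Wittig olefination with a non-stabilised ylide forms the C11=C12 bond and brings in C13 with its configuration from 18; the alkene geometry is irrelevant because it is hydrogenated next, and the low temperature limits β-elimination of the C8 silyloxy group.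

Step 16
Reactants: 23 Wittig product (see step 15)
Product: 24 tert-butyl (3S)-5-[(4a'R,5'S,6'R,8a'S)-6'-(tert-butyldimethylsilyloxy)-2,2,4a'-trimethyloctahydro-2'H-spiro[1,3-dioxane-5,1'-naphthalen]-5'-yl]-3-methylpentanoate
Conditions: H2 (1–3 atm), PtO2, EtOAc, rt
Reagents that add atoms: none
Why: Heterogeneous catalytic hydrogenation saturates both disubstituted alkenes (C6=C7 and C11=C12) without creating a stereocentre; platinum is chosen to avoid hydrogenolysis of the allylic C8–O bond.

Step 17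
Reactants: 24 saturated acetonide (see step 16)
Product: 25 tert-butyl (3S)-5-[(1S,2R,4aS,8aR)-2-(tert-butyldimethylsilyloxy)-5,5-bis(hydroxymethyl)-8a-methyldecahydronaphthalen-1-yl]-3-methylpentanoate
Conditions: PPTS, MeOH, 40 °C
Reagents that add atoms: none
Why: Acid-catalysed transacetalisation to methanol removes the acetonide, while the hindered secondary silyl ether and the tert-butyl ester should survive the weak acid.

Step 18
Reactants: 25 diol (see step 17)
Product: 26 tert-butyl (3S)-5-[(1S,2R,4aS,5S,8aR)-2-(tert-butyldimethylsilyloxy)-5-(hydroxymethyl)-8a-methyl-5-(pivaloyloxymethyl)decahydronaphthalen-1-yl]-3-methylpentanoate (pivalate on the equatorial arm C18, free hydroxy group on the axial arm C19)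
Conditions: t-BuCOCl (1.05 equiv), pyridine, CH2Cl2, −20 → 0 °C
Reagents that add atoms: pivaloyl chloride, CC(C)(C)C(=O)Cl
Why: Kinetically selective acylation of the equatorial hydroxymethyl group, the axial one being syn-axial to the C10 methyl group; this choice between the two diastereotopic arms sets the configuration of C4.

Step 19
Reactants: 26 mono-pivalate (see step 18)
Product: 27 tert-butyl (3S)-5-[(1S,2R,4aS,5R,8aR)-2-(tert-butyldimethylsilyloxy)-5-formyl-8a-methyl-5-(pivaloyloxymethyl)decahydronaphthalen-1-yl]-3-methylpentanoate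
Conditions: Dess–Martin periodinane, NaHCO3, CH2Cl2, rt
Reagents that add atoms: none
Why: Dess–Martin oxidation of the remaining neopentyl primary alcohol gives the non-enolisable C19 aldehyde under buffered, non-basic conditions that exclude acyl migration.

Step 20
Reactants: 27 C19 aldehyde (see step 19)
Product: 29 tert-butyl (3S)-5-[(1S,2R,4aS,5S,8aR)-2-(tert-butyldimethylsilyloxy)-5,8a-dimethyl-5-(pivaloyloxymethyl)decahydronaphthalen-1-yl]-3-methylpentanoate, via tosylhydrazone 28 (not isolated)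
Conditions: TsNHNH2, THF, 50 °C; then catecholborane, CHCl3, 0 °C; NaOAc·3H2O, reflux
Reagents that add atoms: none
Why: Reductive deoxygenation through the tosylhydrazone (hydride addition to C=N, then loss of sulfinate and N2 from the diazene), a mild Wolff–Kishner-type reduction that tolerates both esters and the silyl ether and turns C19 into the axial methyl group.

Step 21
Reactants: 29 C19-methyl silyl ether (see step 20)
Product: 30 tert-butyl (3S)-5-[(1S,2R,4aS,5S,8aR)-2-hydroxy-5,8a-dimethyl-5-(pivaloyloxymethyl)decahydronaphthalen-1-yl]-3-methylpentanoate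
Conditions: Bu4NF, THF, 50 °C
Reagents that add atoms: none
Why: Fluoride-induced desilylation of the hindered axial C8 silyl ether; the neopentyl pivalate and the tert-butyl ester are stable to fluoride.

Step 22
Reactants: 30 C8 alcohol (see step 21)
Product: 31 tert-butyl (3S)-5-[(1S,4aS,5S,8aR)-5,8a-dimethyl-2-oxo-5-(pivaloyloxymethyl)decahydronaphthalen-1-yl]-3-methylpentanoate
Conditions: Dess–Martin periodinane, NaHCO3, CH2Cl2, rt
Reagents that add atoms: none
Why: Dess–Martin oxidation of the secondary alcohol gives the C8 ketone; the adjacent C9 stereocentre carries its chain equatorially and should not epimerise.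

Step 23
Reactants: 31 C8 ketone (see step 22)
Product: 32 tert-butyl (3S)-5-[(1R,4aS,5S,8aS)-5,8a-dimethyl-2-methylidene-5-(pivaloyloxymethyl)decahydronaphthalen-1-yl]-3-methylpentanoate
Conditions: Ph3PCH3Br, KOtBu, toluene, 80 °C
Reagents that add atoms: methyltriphenylphosphonium bromide, [Br-].C[P+](c1ccccc1)(c1ccccc1)c1ccccc1
Why: Wittig methylenation of the hindered ketone adds C17; the pivalate and the tert-butyl ester are too hindered to react with the ylide, and C9 stays in its more stable equatorial configuration (the descriptors change only through priority).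

Step 24
Reactants: 32 8(17)-alkene (see step 23)
Product: 33 tert-butyl (3S)-5-[(1'S,2S,4a'S,5'S,8a'R)-5',8a'-dimethyl-5'-(pivaloyloxymethyl)octahydro-1'H-spiro[oxirane-2,2'-naphthalen]-1'-yl]-3-methylpentanoate (oxirane oxygen on the face opposite to the C10 methyl)
Conditions: mCPBA, NaHCO3, CH2Cl2, 0 °C
Reagents that add atoms: 3-chloroperoxybenzoic acid, OOC(=O)c1cccc(Cl)c1
Why: Prilezhaev epoxidation; the peracid should attack the exocyclic alkene from the face opposite to the axial C10 methyl group, so the oxygen becomes equatorial and C8 obtains its final configuration.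

Step 25
Reactants: 33 8,17-epoxide (see step 24)
Product: 34 (3S)-5-[(1S,2S,4aS,5S,8aR)-2-hydroxy-5-(hydroxymethyl)-2,5,8a-trimethyldecahydronaphthalen-1-yl]-3-methylpentan-1-ol
Conditions: LiAlH4, THF, 0 °C → reflux
Reagents that add atoms: none
Why: Hydride opens the epoxide by SN2 at the primary carbon C17 to give the tertiary alcohol with the axial methyl group, and in the same step cleaves the pivalate and reduces the tert-butyl ester to the C15 alcohol.

Step 26
Reactants: 34 triol (see step 25)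
Product: 35 (1S,2S,4aS,5S,8aR)-1-[(3S)-5-(tert-butyldimethylsilyloxy)-3-methylpentyl]-5-(hydroxymethyl)-2,5,8a-trimethyldecahydronaphthalen-2-ol
Conditions: TBSCl (1.05 equiv), imidazole, CH2Cl2, −20 °C
Reagents that add atoms: tert-butyldimethylsilyl chloride, CC(C)(C)[Si](C)(C)Cl
Why: Selective silylation of the unhindered primary C15 hydroxy group in the presence of the neopentyl C18 and the tertiary C8 hydroxy groups.

Step 27
Reactants: 35 C15 silyl ether (see step 26)
Product: 36 [(1S,2S,4aS,5S,8aR)-1-{(3S)-5-(tert-butyldimethylsilyloxy)-3-methylpentyl}-2-hydroxy-2,5,8a-trimethyldecahydronaphthalen-5-yl]methyl (2Z)-2-methylbut-2-enoate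
Conditions: angelic acid, 2,4,6-trichlorobenzoyl chloride, Et3N, toluene, rt; then 35, 80 °C
Reagents that add atoms: angelic acid, C/C=C(/C)C(=O)O
Why: Yamaguchi-type esterification through the 2,4,6-trichlorobenzoyl mixed anhydride acylates the neopentyl C18 alcohol without Z to E isomerisation of the angelate; the tertiary alcohol is too hindered to react.

Step 28
Reactants: 36 silylated angelate (see step 27)
Product: 37 [(1S,2S,4aS,5S,8aR)-2-hydroxy-1-{(3S)-5-hydroxy-3-methylpentyl}-2,5,8a-trimethyldecahydronaphthalen-5-yl]methyl (2Z)-2-methylbut-2-enoate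
Conditions: HF·pyridine, pyridine, THF, 0 °C → rt
Reagents that add atoms: none
Why: Buffered fluoride desilylation of the primary silyl ether under conditions that should neither isomerise the angelate nor dehydrate the tertiary alcohol.

Step 29
Reactants: 37 hydroxy angelate (see step 28)
Product: 38 3-{[(3S)-5-{(1S,2S,4aS,5S,8aR)-2-hydroxy-2,5,8a-trimethyl-5-[(2Z)-2-methylbut-2-enoyloxymethyl]decahydronaphthalen-1-yl}-3-methylpentyl]oxy}-3-oxopropanoic acid (target; labdane locants 4S,5S,8S,9S,10R,13S)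
Conditions: Meldrum's acid, toluene, 90 °C
Reagents that add atoms: Meldrum's acid, CC1(C)OC(=O)CC(=O)O1
Why: Ring-opening acylation of the primary alcohol by Meldrum's acid with loss of acetone gives the hydrogen malonate directly; the tertiary alcohol should not react at this temperature.

**Compound list**

1 | geranyl acetate, (2E)-3,7-dimethylocta-2,6-dien-1-yl acetate | CC(C)=CCC/C(C)=C/COC(C)=O | starting material
2 | (2E)-5-(5,5-dimethyl-1,2,4-trioxolan-3-yl)-3-methylpent-2-en-1-yl acetate (ozonide) | CC(=O)OC/C=C(\C)CCC1OOC(C)(C)O1 | intermediate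
3 | (2E)-3-methyl-6-oxohex-2-en-1-yl acetate | CC(=O)OC/C=C(\C)CCC=O | intermediate
4 | (2E)-6-hydroxy-3-methylhex-2-en-1-yl acetate | CC(=O)OC/C=C(\C)CCCO | intermediate
5 | (2E)-6-iodo-3-methylhex-2-en-1-yl acetate | CC(=O)OC/C=C(\C)CCCI | intermediate
6 | diethyl allylmalonate | CCOC(=O)C(CC=C)C(=O)OCC | starting material
7 | sodium enolate of diethyl allylmalonate | [Na+].CCOC(=O)[C-](CC=C)C(=O)OCC | intermediate
8 | diethyl 2-[(4E)-6-acetoxy-4-methylhex-4-en-1-yl]-2-allylmalonate | CCOC(=O)C(CC=C)(CCC/C(C)=C/COC(C)=O)C(=O)OCC | intermediate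
9 | 2-allyl-2-[(4E)-6-hydroxy-4-methylhex-4-en-1-yl]propane-1,3-diol | OCC(CO)(CC=C)CCC/C(C)=C/CO | intermediate
10 | (2E)-6-(5-allyl-2,2-dimethyl-1,3-dioxan-5-yl)-3-methylhex-2-en-1-ol | CC1(C)OCC(CC=C)(CCC/C(C)=C/CO)CO1 | intermediate
11 | (2E)-6-(5-allyl-2,2-dimethyl-1,3-dioxan-5-yl)-3-methylhex-2-en-1-yl pivalate | CC1(C)OCC(CC=C)(CCC/C(C)=C/COC(=O)C(C)(C)C)CO1 | intermediate
12 | acrolein | C=CC=O | starting material
13 | (2E)-6-{2,2-dimethyl-5-[(2E)-4-oxobut-2-en-1-yl]-1,3-dioxan-5-yl}-3-methylhex-2-en-1-yl pivalate | CC1(C)OCC(C/C=C/C=O)(CCC/C(C)=C/COC(=O)C(C)(C)C)CO1 | intermediate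
14 | (2E)-6-{5-[(1E,3E)-4-(tert-butyldimethylsilyloxy)buta-1,3-dien-1-yl]-2,2-dimethyl-1,3-dioxan-5-yl}-3-methylhex-2-en-1-yl pivalate | CC1(C)OCC(/C=C/C=C/O[Si](C)(C)C(C)(C)C)(CCC/C(C)=C/COC(=O)C(C)(C)C)CO1 | intermediate
15 | (2E)-6-{5-[(1E,3E)-4-(tert-butyldimethylsilyloxy)buta-1,3-dien-1-yl]-2,2-dimethyl-1,3-dioxan-5-yl}-3-methylhex-2-en-1-ol | CC1(C)OCC(/C=C/C=C/O[Si](C)(C)C(C)(C)C)(CCC/C(C)=C/CO)CO1 | intermediate
16 | (2E)-6-{5-[(1E,3E)-4-(tert-butyldimethylsilyloxy)buta-1,3-dien-1-yl]-2,2-dimethyl-1,3-dioxan-5-yl}-3-methylhex-2-enal | O=C/C=C(\C)CCCC1(COC(C)(C)OC1)/C=C/C=C/O[Si](C)(C)C(C)(C)C | intermediate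
17 | (4a'R,5'S,6'R,8a'S)-6'-(tert-butyldimethylsilyloxy)-2,2,4a'-trimethyl-3',4',4a',5',6',8a'-hexahydro-2'H-spiro[1,3-dioxane-5,1'-naphthalene]-5'-carbaldehyde | CC1(C)OCC2(CO1)CCC[C@]3(C)[C@@H]2C=C[C@@H](O[Si](C)(C)C(C)(C)C)[C@H]3C=O | intermediate
18 | (2R)-4-tert-butoxy-2-methyl-4-oxobutanoic acid | OC(=O)[C@H](C)CC(=O)OC(C)(C)C | starting material
19 | tert-butyl (3R)-4-hydroxy-3-methylbutanoate | OC[C@H](C)CC(=O)OC(C)(C)C | intermediate
20 | tert-butyl (3R)-4-iodo-3-methylbutanoate | IC[C@H](C)CC(=O)OC(C)(C)C | intermediate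
21 | [(2R)-4-tert-butoxy-2-methyl-4-oxobutyl]triphenylphosphonium iodide | [I-].CC(C)(C)OC(=O)C[C@@H](C)C[P+](c1ccccc1)(c1ccccc1)c1ccccc1 | intermediate
22 | tert-butyl (3R)-3-methyl-4-(triphenyl-λ5-phosphanylidene)butanoate (ylide) | CC(C)(C)OC(=O)C[C@@H](C)C=P(c1ccccc1)(c1ccccc1)c1ccccc1 | intermediate
23 | tert-butyl (3R,4Z)-5-[(4a'R,5'S,6'R,8a'S)-6'-(tert-butyldimethylsilyloxy)-2,2,4a'-trimethyl-3',4',4a',5',6',8a'-hexahydro-2'H-spiro[1,3-dioxane-5,1'-naphthalen]-5'-yl]-3-methylpent-4-enoate | CC1(C)OCC2(CO1)CCC[C@]3(C)[C@@H]2C=C[C@@H](O[Si](C)(C)C(C)(C)C)[C@H]3/C=C\[C@H](C)CC(=O)OC(C)(C)C | intermediate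
24 | tert-butyl (3S)-5-[(4a'R,5'S,6'R,8a'S)-6'-(tert-butyldimethylsilyloxy)-2,2,4a'-trimethyloctahydro-2'H-spiro[1,3-dioxane-5,1'-naphthalen]-5'-yl]-3-methylpentanoate | CC1(C)OCC2(CO1)CCC[C@]3(C)[C@@H]2CC[C@@H](O[Si](C)(C)C(C)(C)C)[C@H]3CC[C@H](C)CC(=O)OC(C)(C)C | intermediate
25 | tert-butyl (3S)-5-[(1S,2R,4aS,8aR)-2-(tert-butyldimethylsilyloxy)-5,5-bis(hydroxymethyl)-8a-methyldecahydronaphthalen-1-yl]-3-methylpentanoate | OCC1(CO)CCC[C@]2(C)[C@@H]1CC[C@@H](O[Si](C)(C)C(C)(C)C)[C@H]2CC[C@H](C)CC(=O)OC(C)(C)C | intermediate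
26 | tert-butyl (3S)-5-[(1S,2R,4aS,5S,8aR)-2-(tert-butyldimethylsilyloxy)-5-(hydroxymethyl)-8a-methyl-5-(pivaloyloxymethyl)decahydronaphthalen-1-yl]-3-methylpentanoate | CC(C)(C)C(=O)OC[C@@]1(CO)CCC[C@]2(C)[C@@H]1CC[C@@H](O[Si](C)(C)C(C)(C)C)[C@H]2CC[C@H](C)CC(=O)OC(C)(C)C | intermediate
27 | tert-butyl (3S)-5-[(1S,2R,4aS,5R,8aR)-2-(tert-butyldimethylsilyloxy)-5-formyl-8a-methyl-5-(pivaloyloxymethyl)decahydronaphthalen-1-yl]-3-methylpentanoate | CC(C)(C)C(=O)OC[C@@]1(C=O)CCC[C@]2(C)[C@@H]1CC[C@@H](O[Si](C)(C)C(C)(C)C)[C@H]2CC[C@H](C)CC(=O)OC(C)(C)C | intermediate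
28 | (E)-4-methylbenzenesulfonylhydrazone of 27 (5S) | CC(C)(C)C(=O)OC[C@@]1(/C=N/NS(=O)(=O)c3ccc(C)cc3)CCC[C@]2(C)[C@@H]1CC[C@@H](O[Si](C)(C)C(C)(C)C)[C@H]2CC[C@H](C)CC(=O)OC(C)(C)C | intermediate
29 | tert-butyl (3S)-5-[(1S,2R,4aS,5S,8aR)-2-(tert-butyldimethylsilyloxy)-5,8a-dimethyl-5-(pivaloyloxymethyl)decahydronaphthalen-1-yl]-3-methylpentanoate | CC(C)(C)C(=O)OC[C@@]1(C)CCC[C@]2(C)[C@@H]1CC[C@@H](O[Si](C)(C)C(C)(C)C)[C@H]2CC[C@H](C)CC(=O)OC(C)(C)C | intermediate
30 | tert-butyl (3S)-5-[(1S,2R,4aS,5S,8aR)-2-hydroxy-5,8a-dimethyl-5-(pivaloyloxymethyl)decahydronaphthalen-1-yl]-3-methylpentanoate | CC(C)(C)C(=O)OC[C@@]1(C)CCC[C@]2(C)[C@@H]1CC[C@@H](O)[C@H]2CC[C@H](C)CC(=O)OC(C)(C)C | intermediate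
31 | tert-butyl (3S)-5-[(1S,4aS,5S,8aR)-5,8a-dimethyl-2-oxo-5-(pivaloyloxymethyl)decahydronaphthalen-1-yl]-3-methylpentanoate | CC(C)(C)C(=O)OC[C@@]1(C)CCC[C@]2(C)[C@@H]1CCC(=O)[C@H]2CC[C@H](C)CC(=O)OC(C)(C)C | intermediate
32 | tert-butyl (3S)-5-[(1R,4aS,5S,8aS)-5,8a-dimethyl-2-methylidene-5-(pivaloyloxymethyl)decahydronaphthalen-1-yl]-3-methylpentanoate | CC(C)(C)C(=O)OC[C@@]1(C)CCC[C@]2(C)[C@@H]1CCC(=C)[C@H]2CC[C@H](C)CC(=O)OC(C)(C)C | intermediate
33 | tert-butyl (3S)-5-[(1'S,2S,4a'S,5'S,8a'R)-5',8a'-dimethyl-5'-(pivaloyloxymethyl)octahydro-1'H-spiro[oxirane-2,2'-naphthalen]-1'-yl]-3-methylpentanoate | CC(C)(C)C(=O)OC[C@@]1(C)CCC[C@]2(C)[C@@H]1CC[C@]3(OC3)[C@H]2CC[C@H](C)CC(=O)OC(C)(C)C | intermediate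
34 | (3S)-5-[(1S,2S,4aS,5S,8aR)-2-hydroxy-5-(hydroxymethyl)-2,5,8a-trimethyldecahydronaphthalen-1-yl]-3-methylpentan-1-ol | OC[C@@]1(C)CCC[C@]2(C)[C@@H]1CC[C@](C)(O)[C@H]2CC[C@H](C)CCO | intermediate
35 | (1S,2S,4aS,5S,8aR)-1-[(3S)-5-(tert-butyldimethylsilyloxy)-3-methylpentyl]-5-(hydroxymethyl)-2,5,8a-trimethyldecahydronaphthalen-2-ol | OC[C@@]1(C)CCC[C@]2(C)[C@@H]1CC[C@](C)(O)[C@H]2CC[C@H](C)CCO[Si](C)(C)C(C)(C)C | intermediate
36 | [(1S,2S,4aS,5S,8aR)-1-{(3S)-5-(tert-butyldimethylsilyloxy)-3-methylpentyl}-2-hydroxy-2,5,8a-trimethyldecahydronaphthalen-5-yl]methyl (2Z)-2-methylbut-2-enoate | C/C=C(/C)C(=O)OC[C@@]1(C)CCC[C@]2(C)[C@@H]1CC[C@](C)(O)[C@H]2CC[C@H](C)CCO[Si](C)(C)C(C)(C)C | intermediate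
37 | [(1S,2S,4aS,5S,8aR)-2-hydroxy-1-{(3S)-5-hydroxy-3-methylpentyl}-2,5,8a-trimethyldecahydronaphthalen-5-yl]methyl (2Z)-2-methylbut-2-enoate | C/C=C(/C)C(=O)OC[C@@]1(C)CCC[C@]2(C)[C@@H]1CC[C@](C)(O)[C@H]2CC[C@H](C)CCO | intermediate
38 | 3-{[(3S)-5-{(1S,2S,4aS,5S,8aR)-2-hydroxy-2,5,8a-trimethyl-5-[(2Z)-2-methylbut-2-enoyloxymethyl]decahydronaphthalen-1-yl}-3-methylpentyl]oxy}-3-oxopropanoic acid | C/C=C(/C)C(=O)OC[C@@]1(C)CCC[C@]2(C)[C@@H]1CC[C@](C)(O)[C@H]2CC[C@H](C)CCOC(=O)CC(=O)O | target

**Step count and risks**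

Total: 29 steps. Longest linear sequence: 26 steps (steps 1–11 and 15–29, from geranyl acetate); the side-chain salt 21 takes 3 steps (12–14).

Steps most likely to fail:

1. Step 11. The cycloaddition may be outrun by silyl transfer from the dienol ether to the acid catalyst (desilylative Mukaiyama–Michael paths), or the hindered β,β-disubstituted enal may react with low facial discrimination. The fallback uses known chemistry and sets out from 16: an achiral Me2AlCl-promoted intramolecular Diels–Alder reaction (CH2Cl2, −78 → −20 °C), a known reaction class for trienals, should give 17 as the racemate, that is, together with the mirror-image cycloadduct F1. NaBH4 reduction then gives the primary alcohol F2 and the enantiomeric alcohol F3. Esterification with (S)-2-methoxy-2-phenylacetic acid (DCC, DMAP) gives the mandelate ester F4 and the diastereomeric ester F5, which are separated by chromatography. Methanolysis of F4 (K2CO3, MeOH) returns F2, and Dess–Martin oxidation leads back to the route at 17.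

2. Step 15. Addition of the β-branched ylide to the congested C11 aldehyde may be slow, so that base-induced loss of silanol across C8–C9 competes. The fallback sets out from 20 and 17 and replaces the Wittig reaction by a Julia–Kocienski olefination. Iodide 20 and 1-phenyl-1H-tetrazole-5-thiol (K2CO3, DMF) give the tetrazolyl sulfide F6, which is oxidised (H2O2, (NH4)6Mo7O24·4H2O, EtOH) to the tetrazolyl sulfone F7. KN(SiMe3)2 is then added to a mixture of F7 and 17 (DME, −60 °C), so that the smaller and more nucleophilic sulfonyl carbanion is trapped as it forms, giving the (E)-alkene F8. Hydrogenation under the conditions of step 16 comes back to the route at 24.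

3. Step 18. Kinetic discrimination between the equatorial and the axial hydroxymethyl group may be insufficient, leading to acylation of the wrong arm or of both. The fallback sets out from 25 and changes the mode of activation: heating with Bu2SnO (toluene, reflux, removal of water) gives the dibutylstannylene acetal F9, in which the less hindered, equatorial tin-bound oxygen is the more nucleophilic one. Addition of t-BuCOCl at 0 °C and aqueous work-up should then deliver the mono-pivalate, coming back to the route at 26.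

**Further compounds**

F1 | step 11 | (4a'S,5'R,6'S,8a'R)-6'-(tert-butyldimethylsilyloxy)-2,2,4a'-trimethyl-3',4',4a',5',6',8a'-hexahydro-2'H-spiro[1,3-dioxane-5,1'-naphthalene]-5'-carbaldehyde (mirror image of 17) | CC1(C)OCC2(CO1)CCC[C@@]3(C)[C@H]2C=C[C@H](O[Si](C)(C)C(C)(C)C)[C@@H]3C=O
F2 | step 11 | [(4a'R,5'R,6'R,8a'S)-6'-(tert-butyldimethylsilyloxy)-2,2,4a'-trimethyl-3',4',4a',5',6',8a'-hexahydro-2'H-spiro[1,3-dioxane-5,1'-naphthalen]-5'-yl]methanol | CC1(C)OCC2(CO1)CCC[C@]3(C)[C@@H]2C=C[C@@H](O[Si](C)(C)C(C)(C)C)[C@H]3CO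
F3 | step 11 | [(4a'S,5'S,6'S,8a'R)-6'-(tert-butyldimethylsilyloxy)-2,2,4a'-trimethyl-3',4',4a',5',6',8a'-hexahydro-2'H-spiro[1,3-dioxane-5,1'-naphthalen]-5'-yl]methanol (enantiomer of F2) | CC1(C)OCC2(CO1)CCC[C@@]3(C)[C@H]2C=C[C@H](O[Si](C)(C)C(C)(C)C)[C@@H]3CO
F4 | step 11 | (S)-2-methoxy-2-phenylacetate of F2 | CC1(C)OCC2(CO1)CCC[C@]3(C)[C@@H]2C=C[C@@H](O[Si](C)(C)C(C)(C)C)[C@H]3COC(=O)[C@@H](OC)c4ccccc4
F5 | step 11 | (S)-2-methoxy-2-phenylacetate of F3 | CC1(C)OCC2(CO1)CCC[C@@]3(C)[C@H]2C=C[C@H](O[Si](C)(C)C(C)(C)C)[C@@H]3COC(=O)[C@@H](OC)c4ccccc4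
F6 | step 15 | tert-butyl (3R)-3-methyl-4-[(1-phenyl-1H-tetrazol-5-yl)sulfanyl]butanoate | CC(C)(C)OC(=O)C[C@@H](C)CSc1nnnn1-c1ccccc1
F7 | step 15 | tert-butyl (3R)-3-methyl-4-[(1-phenyl-1H-tetrazol-5-yl)sulfonyl]butanoate | CC(C)(C)OC(=O)C[C@@H](C)CS(=O)(=O)c1nnnn1-c1ccccc1
F8 | step 15 | tert-butyl (3R,4E)-5-[(4a'R,5'S,6'R,8a'S)-6'-(tert-butyldimethylsilyloxy)-2,2,4a'-trimethyl-3',4',4a',5',6',8a'-hexahydro-2'H-spiro[1,3-dioxane-5,1'-naphthalen]-5'-yl]-3-methylpent-4-enoate | CC1(C)OCC2(CO1)CCC[C@]3(C)[C@@H]2C=C[C@@H](O[Si](C)(C)C(C)(C)C)[C@H]3/C=C/[C@H](C)CC(=O)OC(C)(C)C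
F9 | step 18 | dibutylstannylene acetal of diol 25 | CCCC[Sn]1(CCCC)OCC2(CO1)CCC[C@]3(C)[C@@H]2CC[C@@H](O[Si](C)(C)C(C)(C)C)[C@H]3CC[C@H](C)CC(=O)OC(C)(C)C
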